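**Retrosynthetic overview**
- Target ⇐ its triethylsilyl (TES) ether ⇐ bromohydrin ⇐ (R)-epoxide ⇐ trisubstituted alkene of a homoprenyl chain (Br enters with inversion; Cl then enters at the tertiary carbon with retention at CHBr).
- 7-Oxabicyclo[2.2.1]heptane ⇐ cis-4-methylidenecyclohexanol by transannular alkoxymercuration. The ether bridge is formed second; the methylidene carbon becomes the bridgehead methyl.
- Cyclohexane (formed first) ⇐ acyclic bromo-dienone by a nickel-mediated reductive ring closure. The bromoalkene carbon, a masked acetone carbonyl carbon, attacks the enone β-carbon as an acyl-anion-type nucleophile.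
- The quaternary carbon comes from anti-alkylation of the resulting silyl enol ether; the ring carbinol from hydride reduction.
- Bromo-dienone ⇐ enone from (S)-linalool (ozonolysis, Wittig) + 2,3-dibromopropene, used as a reversed-polarity acetone unit (acetonyl cation first, masked acetonyl anion second).

Assumption: (S)-(+)-linalool of high enantiomeric purity is taken as commercial; the enantiomer of the chiral ligand in step 5 is chosen so that the new stereocentre is formed as drawn.

**Step 1**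
Reactants: 1 (3S)-3,7-dimethylocta-1,6-dien-3-ol [(S)-(+)-linalool]
Product: 2 triethyl{[(3S)-3,7-dimethylocta-1,6-dien-3-yl]oxy}silane
Conditions: Et3SiOTf, 2,6-lutidine, CH2Cl2, −78 → 0 °C
Reagents that add atoms: triethylsilyl trifluoromethanesulfonate, CC[Si](CC)(CC)OS(=O)(=O)C(F)(F)F
Why: O-silylation of the hindered tertiary allylic alcohol with a silyl triflate, which later prevents oxa-Michael addition to the enone and masks the alcohol during chlorination; no stereocentre is touched.

**Step 2**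
Reactants: 2 triethyl{[(3S)-3,7-dimethylocta-1,6-dien-3-yl]oxy}silane
Product: 4 (4S)-4-methyl-4-[(triethylsilyl)oxy]hex-5-enal, via secondary ozonide 3 (not isolated)
Conditions: O3 (1.0 equiv, Sudan Red 7B end point), CH2Cl2, −78 °C; then Me2S, −78 °C → rt
Reagents that add atoms: ozone, [O-][O+]=O
Why: Chemoselective ozonolysis, since the electron-rich trisubstituted alkene reacts far faster than the monosubstituted vinyl group; reductive work-up gives the aldehyde and the carbinol centre is untouched.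

**Step 3**
Reactants: 4 (4S)-4-methyl-4-[(triethylsilyl)oxy]hex-5-enal; 5 3-(triphenyl-λ5-phosphanylidene)butan-2-one
Product: 6 (3E,7S)-3,7-dimethyl-7-[(triethylsilyl)oxy]nona-3,8-dien-2-one
Conditions: toluene, 90 °C
Reagents that add atoms: none
Why: Wittig olefination with a stabilised α-methyl acyl ylide gives the (E)-trisubstituted enone.

**Step 4**
Reactants: 6 (3E,7S)-3,7-dimethyl-7-[(triethylsilyl)oxy]nona-3,8-dien-2-one; 7 2,3-dibromoprop-1-ene
Product: 9 (6E,10S)-2-bromo-6,10-dimethyl-10-[(triethylsilyl)oxy]dodeca-1,6,11-trien-5-one, via lithium enolate 8 (not isolated)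
Conditions: LiN(iPr)2, THF, −78 °C; then 7, −78 → 0 °C
Reagents that add atoms: none
Why: Kinetic α′-deprotonation gives the cross-conjugated enolate, which is allylated (SN2) by 2,3-dibromopropene acting as an acetonyl-cation (enolonium) equivalent, so two carbons that are each α to an oxygenated carbon are joined; the vinylic bromide is untouched.

**Step 5**
Reactants: 9 (6E,10S)-2-bromo-6,10-dimethyl-10-[(triethylsilyl)oxy]dodeca-1,6,11-trien-5-one
Product: 10 triethyl[((3R)-2-methyl-4-methylidene-3-{(3S)-3-methyl-3-[(triethylsilyl)oxy]pent-4-en-1-yl}cyclohex-1-en-1-yl)oxy]silane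
Conditions: NiBr2·glyme (10 mol%), iPr-PyBox (12 mol%, enantiomer as required for the 3R ring centre), Mn powder, Et3SiCl, DMF, 25 °C
Reagents that add atoms: chlorotriethylsilane, CC[Si](Cl)(CC)CC
Why: Proposed new method: zerovalent nickel and the silyl chloride turn the enone into a 1-siloxyallylnickel species, Mn reduction and intramolecular oxidative addition of the C–Br bond give an alkenyl(allyl)nickel that reductively eliminates at the former β-carbon (six-membered ring, enone carbonyl inside the ring), so the bromoalkene carbon (the masked carbonyl carbon of an acetone unit) acts as an acyl-anion-type nucleophile in an electrophile–electrophile coupling and the enolate is trapped regiospecifically as its silyl ether; the chiral PyBox ligand sets the single new stereocentre (3R) by face selection at the allyl terminus; the closest known reactions are the racemic intermolecular nickel/Mn/chlorosilane reductive conjugate addition of alkenyl and aryl halides to enones and nickel-catalysed enantioselective reductive cyclisations with chiral N-ligands.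

**Step 6**
Reactants: 10 triethyl[((3R)-2-methyl-4-methylidene-3-{(3S)-3-methyl-3-[(triethylsilyl)oxy]pent-4-en-1-yl}cyclohex-1-en-1-yl)oxy]silane; 11 5-bromo-2-methylpent-2-ene
Product: 13 (2S,3R)-2-methyl-4-methylidene-2-(4-methylpent-3-en-1-yl)-3-{(3S)-3-methyl-3-[(triethylsilyl)oxy]pent-4-en-1-yl}cyclohexan-1-one, via lithium enolate 12 (not isolated)
Conditions: MeLi, THF, 0 °C → rt; then 11, HMPA, Bu4NI (10 mol%), −20 °C → rt
Reagents that add atoms: none
Why: MeLi cleaves only the enol silyl ether to the regiodefined tetrasubstituted enolate, and SN2 alkylation occurs anti to the C-3 side chain (held pseudoaxial by allylic strain against the 2-methyl and 4-methylidene groups), setting the quaternary centre (2S) with the new chain trans to it.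

**Step 7**
Reactants: 13 (2S,3R)-2-methyl-4-methylidene-2-(4-methylpent-3-en-1-yl)-3-{(3S)-3-methyl-3-[(triethylsilyl)oxy]pent-4-en-1-yl}cyclohexan-1-one
Product: 14 (1S,2S,3R)-2-methyl-4-methylidene-2-(4-methylpent-3-en-1-yl)-3-{(3S)-3-methyl-3-[(triethylsilyl)oxy]pent-4-en-1-yl}cyclohexan-1-ol
Conditions: NaBH4, MeOH/THF, 0 °C → rt
Reagents that add atoms: none
Why: Diastereoselective carbonyl reduction: hydride attacks axially on the chair with both chains equatorial and the 2-methyl axial (the axial methyl blocks equatorial attack), giving the equatorial (1S)-alcohol cis to the 2-methyl group and the C-3 side chain.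

**Step 8**
Reactants: 14 (1S,2S,3R)-2-methyl-4-methylidene-2-(4-methylpent-3-en-1-yl)-3-{(3S)-3-methyl-3-[(triethylsilyl)oxy]pent-4-en-1-yl}cyclohexan-1-ol
Product: 16 triethyl{[(3S)-5-[(1R,2S,3S,4S)-1,3-dimethyl-3-(4-methylpent-3-en-1-yl)-7-oxabicyclo[2.2.1]heptan-2-yl]-3-methylpent-1-en-3-yl]oxy}silane, via alkylmercury acetate 15 (not isolated)
Conditions: Hg(OAc)2, THF, 0 °C → rt; then NaBH4, aq NaOH, 0 °C
Reagents that add atoms: none
Why: Transannular Markovnikov alkoxymercuration through a boat conformer puts oxygen on the substituted alkene carbon, and demercuration turns the methylidene carbon into the bridgehead methyl; the new quaternary centre is dictated by the bridge geometry (oxymercuration–demercuration).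

**Step 9**
Reactants: 16 triethyl{[(3S)-5-[(1R,2S,3S,4S)-1,3-dimethyl-3-(4-methylpent-3-en-1-yl)-7-oxabicyclo[2.2.1]heptan-2-yl]-3-methylpent-1-en-3-yl]oxy}silane
Product: 17 triethyl{[(3S)-5-[(1R,2S,3S,4S)-3-{2-[(2R)-3,3-dimethyloxiran-2-yl]ethyl}-1,3-dimethyl-7-oxabicyclo[2.2.1]heptan-2-yl]-3-methylpent-1-en-3-yl]oxy}silane
Conditions: Shi ketone (D-fructose-derived, 30 mol%), Oxone (2KHSO5·KHSO4·K2SO4), K2CO3, Bu4NHSO4, MeCN/dimethoxymethane/aq borate buffer (pH 10.5), 0 °C
Reagents that add atoms: Oxone (active component potassium peroxymonosulfate), [K+].[O-]S(=O)(=O)OO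
Why: Shi asymmetric epoxidation: the chiral dioxirane attacks only the electron-rich trisubstituted alkene (the vinyl group is inert) through a spiro transition state, and the D-fructose-derived ketone gives the (R)-epoxide.

**Step 10**
Reactants: 17 triethyl{[(3S)-5-[(1R,2S,3S,4S)-3-{2-[(2R)-3,3-dimethyloxiran-2-yl]ethyl}-1,3-dimethyl-7-oxabicyclo[2.2.1]heptan-2-yl]-3-methylpent-1-en-3-yl]oxy}silane
Product: 18 triethyl{[(3S)-5-[(1R,2S,3S,4S)-3-[(3S)-3-bromo-4-hydroxy-4-methylpentyl]-1,3-dimethyl-7-oxabicyclo[2.2.1]heptan-2-yl]-3-methylpent-1-en-3-yl]oxy}silane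
Conditions: Li2NiBr4, THF, 0 °C → rt; aq phosphate buffer work-up
Reagents that add atoms: dilithium tetrabromonickelate, [Li+].[Li+].Br[Ni-2](Br)(Br)Br
Why: Soft, near-neutral bromide delivery opens the trisubstituted epoxide by SN2 at the less substituted carbon with inversion (R epoxide → S bromide), leaving the tertiary alcohol (regioselective epoxide opening).

**Step 11**
Reactants: 18 triethyl{[(3S)-5-[(1R,2S,3S,4S)-3-[(3S)-3-bromo-4-hydroxy-4-methylpentyl]-1,3-dimethyl-7-oxabicyclo[2.2.1]heptan-2-yl]-3-methylpent-1-en-3-yl]oxy}silane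
Product: 19 triethyl{[(3S)-5-[(1R,2S,3S,4S)-3-[(3S)-3-bromo-4-chloro-4-methylpentyl]-1,3-dimethyl-7-oxabicyclo[2.2.1]heptan-2-yl]-3-methylpent-1-en-3-yl]oxy}silane
Conditions: 1-chloro-N,N,2-trimethylprop-1-en-1-amine (Ghosez reagent), CH2Cl2, 0 °C → rt
Reagents that add atoms: 1-chloro-N,N,2-trimethylprop-1-en-1-amine, CC(C)=C(Cl)N(C)C
Why: Neutral dehydroxychlorination with the α-chloroenamine: the O-imidoyl group ionises with help from the neighbouring bromine and chloride adds to the tertiary carbon, so the CHBr centre keeps its configuration.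

**Step 12**
Reactants: 19 triethyl{[(3S)-5-[(1R,2S,3S,4S)-3-[(3S)-3-bromo-4-chloro-4-methylpentyl]-1,3-dimethyl-7-oxabicyclo[2.2.1]heptan-2-yl]-3-methylpent-1-en-3-yl]oxy}silane
Product: 20 (3S)-5-[(1R,2S,3S,4S)-3-[(3S)-3-bromo-4-chloro-4-methylpentyl]-1,3-dimethyl-7-oxabicyclo[2.2.1]heptan-2-yl]-3-methylpent-1-en-3-ol
Conditions: HF·pyridine, pyridine, THF, 0 °C → rt
Reagents that add atoms: none
Why: Buffered fluoride desilylation frees the tertiary allylic alcohol without touching the alkyl halides or the ether bridge; no stereocentre is affected.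

**Compound list**
1 | (3S)-3,7-dimethylocta-1,6-dien-3-ol [(S)-(+)-linalool] | C=C[C@@](C)(O)CCC=C(C)C | starting material
2 | triethyl{[(3S)-3,7-dimethylocta-1,6-dien-3-yl]oxy}silane | C=C[C@@](C)(O[Si](CC)(CC)CC)CCC=C(C)C | intermediate
3 | 3,3-dimethyl-5-{(3S)-3-methyl-3-[(triethylsilyl)oxy]pent-4-en-1-yl}-1,2,4-trioxolane (secondary ozonide, C-5 epimers, not isolated) | C=C[C@@](C)(O[Si](CC)(CC)CC)CCC1OOC(C)(C)O1 | intermediate
4 | (4S)-4-methyl-4-[(triethylsilyl)oxy]hex-5-enal | C=C[C@@](C)(O[Si](CC)(CC)CC)CCC=O | intermediate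
5 | 3-(triphenyl-λ5-phosphanylidene)butan-2-one | CC(=O)C(C)=P(c1ccccc1)(c1ccccc1)c1ccccc1 | starting material
6 | (3E,7S)-3,7-dimethyl-7-[(triethylsilyl)oxy]nona-3,8-dien-2-one | C=C[C@@](C)(O[Si](CC)(CC)CC)CC/C=C(\C)C(C)=O | intermediate
7 | 2,3-dibromoprop-1-ene | C=C(Br)CBr | starting material
8 | lithium (3E,7S)-3,7-dimethyl-7-[(triethylsilyl)oxy]nona-1,3,8-trien-2-olate (not isolated) | C=C[C@@](C)(O[Si](CC)(CC)CC)CC/C=C(\C)C(=C)O[Li] | intermediate
9 | (6E,10S)-2-bromo-6,10-dimethyl-10-[(triethylsilyl)oxy]dodeca-1,6,11-trien-5-one | C=C[C@@](C)(O[Si](CC)(CC)CC)CC/C=C(\C)C(=O)CCC(Br)=C | intermediate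
10 | triethyl[((3R)-2-methyl-4-methylidene-3-{(3S)-3-methyl-3-[(triethylsilyl)oxy]pent-4-en-1-yl}cyclohex-1-en-1-yl)oxy]silane | C=C[C@@](C)(O[Si](CC)(CC)CC)CC[C@H]1C(C)=C(O[Si](CC)(CC)CC)CCC1=C | intermediate
11 | 5-bromo-2-methylpent-2-ene | CC(C)=CCCBr | starting material
12 | lithium (3R)-2-methyl-4-methylidene-3-{(3S)-3-methyl-3-[(triethylsilyl)oxy]pent-4-en-1-yl}cyclohex-1-en-1-olate (not isolated) | C=C[C@@](C)(O[Si](CC)(CC)CC)CC[C@H]1C(C)=C(O[Li])CCC1=C | intermediate
13 | (2S,3R)-2-methyl-4-methylidene-2-(4-methylpent-3-en-1-yl)-3-{(3S)-3-methyl-3-[(triethylsilyl)oxy]pent-4-en-1-yl}cyclohexan-1-one | C=C[C@@](C)(O[Si](CC)(CC)CC)CC[C@H]1[C@](C)(CCC=C(C)C)C(=O)CCC1=C | intermediate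
14 | (1S,2S,3R)-2-methyl-4-methylidene-2-(4-methylpent-3-en-1-yl)-3-{(3S)-3-methyl-3-[(triethylsilyl)oxy]pent-4-en-1-yl}cyclohexan-1-ol | C=C[C@@](C)(O[Si](CC)(CC)CC)CC[C@H]1[C@](C)(CCC=C(C)C)[C@@H](O)CCC1=C | intermediate
15 | alkylmercury acetate: analogue of 16 with AcOHg–CH2 in place of the bridgehead CH3, same configuration (not isolated) | C=C[C@@](C)(O[Si](CC)(CC)CC)CC[C@H]1[C@](C)(CCC=C(C)C)[C@@H]2CC[C@@]1(C[Hg]OC(C)=O)O2 | intermediate
16 | triethyl{[(3S)-5-[(1R,2S,3S,4S)-1,3-dimethyl-3-(4-methylpent-3-en-1-yl)-7-oxabicyclo[2.2.1]heptan-2-yl]-3-methylpent-1-en-3-yl]oxy}silane | C=C[C@@](C)(O[Si](CC)(CC)CC)CC[C@H]1[C@](C)(CCC=C(C)C)[C@@H]2CC[C@@]1(C)O2 | intermediate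
17 | triethyl{[(3S)-5-[(1R,2S,3S,4S)-3-{2-[(2R)-3,3-dimethyloxiran-2-yl]ethyl}-1,3-dimethyl-7-oxabicyclo[2.2.1]heptan-2-yl]-3-methylpent-1-en-3-yl]oxy}silane | C=C[C@@](C)(O[Si](CC)(CC)CC)CC[C@H]1[C@](C)(CC[C@H]3OC3(C)C)[C@@H]2CC[C@@]1(C)O2 | intermediate
18 | triethyl{[(3S)-5-[(1R,2S,3S,4S)-3-[(3S)-3-bromo-4-hydroxy-4-methylpentyl]-1,3-dimethyl-7-oxabicyclo[2.2.1]heptan-2-yl]-3-methylpent-1-en-3-yl]oxy}silane | C=C[C@@](C)(O[Si](CC)(CC)CC)CC[C@H]1[C@](C)(CC[C@H](Br)C(C)(C)O)[C@@H]2CC[C@@]1(C)O2 | intermediate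
19 | triethyl{[(3S)-5-[(1R,2S,3S,4S)-3-[(3S)-3-bromo-4-chloro-4-methylpentyl]-1,3-dimethyl-7-oxabicyclo[2.2.1]heptan-2-yl]-3-methylpent-1-en-3-yl]oxy}silane | C=C[C@@](C)(O[Si](CC)(CC)CC)CC[C@H]1[C@](C)(CC[C@H](Br)C(C)(C)Cl)[C@@H]2CC[C@@]1(C)O2 | intermediate
20 | (3S)-5-[(1R,2S,3S,4S)-3-[(3S)-3-bromo-4-chloro-4-methylpentyl]-1,3-dimethyl-7-oxabicyclo[2.2.1]heptan-2-yl]-3-methylpent-1-en-3-ol | C=C[C@@](C)(O)CC[C@H]1[C@](C)(CC[C@H](Br)C(C)(C)Cl)[C@@H]2CC[C@@]1(C)O2 | target

**Step count and risks**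
Total step count: 12. Longest linear sequence: 12 steps (from 1).

The three steps most likely to fail:

Step 5 (enantioselective nickel reductive ring closure; unprecedented as an asymmetric intramolecular variant). The fallback sets out from 6 and returns at 13. The kinetic lithium enolate of 6 is alkylated with 2-(3-bromoprop-1-en-2-yl)-4,4,5,5-tetramethyl-1,3,2-dioxaborolane instead of 7, giving the alkenylboronate enone F1. F1 is cyclised by [Rh(cod)OH]2/(R)-BINAP with aq KOH in dioxane: transmetalation to an alkenyl complex of monovalent rhodium, intramolecular 1,4-addition to the enone, then protonation. This boron/rhodium conjugate addition replaces the nickel cross-electrophile coupling and gives the cyclohexanone F2. The lithium enolate of F2 is equilibrated to the more substituted isomer (LiN(SiMe3)2, 0.95 equiv, THF) and alkylated with 11 to rejoin the route at 13.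

Step 6 (quaternary centre by SN2 on an unactivated homoallylic bromide). The fallback sets out from 10 and returns at 13. Enolate 12 is generated as before but is intercepted with 4-methylpent-3-enal, a much faster aldol addition that occurs on the same face, to give the β-hydroxy ketone F3. F3 is converted with 1,1′-thiocarbonyldiimidazole/DMAP into the imidazolylthiocarbonate F4. F4 is deoxygenated with Bu3SnH/AIBN (Barton–McCombie) to give 13.

Step 10 (regiochemistry of bromide opening at the hindered secondary carbon). The fallback sets out from 17 and returns at 19, skipping 18. The epoxide is opened with chloride at the tertiary carbon (pyridinium chloride, CH2Cl2, 0 °C; the secondary C–O bond stays intact) to give the chlorohydrin F5. The secondary alcohol of F5 is then replaced by bromide with inversion (CBr4, PPh3, Appel) to give 19.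

**Further compounds**
F1 | step 5 | (6E,10S)-6,10-dimethyl-2-(4,4,5,5-tetramethyl-1,3,2-dioxaborolan-2-yl)-10-[(triethylsilyl)oxy]dodeca-1,6,11-trien-5-one | C=C[C@@](C)(O[Si](CC)(CC)CC)CC/C=C(\C)C(=O)CCC(=C)B1OC(C)(C)C(C)(C)O1
F2 | step 5 | (3S)-2-methyl-4-methylidene-3-{(3S)-3-methyl-3-[(triethylsilyl)oxy]pent-4-en-1-yl}cyclohexan-1-one (C-2 epimers; same spatial arrangement at C-3 as in 10) | C=C[C@@](C)(O[Si](CC)(CC)CC)CC[C@H]1C(C)C(=O)CCC1=C
F3 | step 6 | (2R,3R)-2-(1-hydroxy-4-methylpent-3-en-1-yl)-2-methyl-4-methylidene-3-{(3S)-3-methyl-3-[(triethylsilyl)oxy]pent-4-en-1-yl}cyclohexan-1-one (carbinol epimers) | C=C[C@@](C)(O[Si](CC)(CC)CC)CC[C@H]1[C@](C)(C(O)CC=C(C)C)C(=O)CCC1=C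
F4 | step 6 | O-[1-[(1R,2R)-1-methyl-3-methylidene-2-{(3S)-3-methyl-3-[(triethylsilyl)oxy]pent-4-en-1-yl}-6-oxocyclohexyl]-4-methylpent-3-en-1-yl] 1H-imidazole-1-carbothioate | C=C[C@@](C)(O[Si](CC)(CC)CC)CC[C@H]1[C@](C)(C(OC(=S)n2ccnc2)CC=C(C)C)C(=O)CCC1=C
F5 | step 10 | triethyl{[(3S)-5-[(1R,2S,3S,4S)-3-[(3R)-4-chloro-3-hydroxy-4-methylpentyl]-1,3-dimethyl-7-oxabicyclo[2.2.1]heptan-2-yl]-3-methylpent-1-en-3-yl]oxy}silane | C=C[C@@](C)(O[Si](CC)(CC)CC)CC[C@H]1[C@](C)(CC[C@@H](O)C(C)(C)Cl)[C@@H]2CC[C@@]1(C)O2
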